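The route rests on ring B. The quaternary C10 methyl (C14) is β, cis to the C9 oxygen and trans to H5 (eudesmane numbering; ring A = C1–C5 and C10, ring B = C5–C10). C14 is therefore passed as a CH2 group from a 9β-hydroxyl to a C10=C1 alkene, and the C1–C14 bond of the resulting cyclopropane is cut later.
Late disconnections: C12 acid from the isopropenyl methyl group (Riley, Dess–Martin, Pinnick); C9–O acyl bond (Steglich); 9β-ol from the 9-ketone (Li/NH3); C7–C11 by axial cuprate addition to a 7-en-9-one (Saegusa–Ito).
Middle: 10β-methyl by hydrogenolysis of the cyclopropane; 4α-OH/4β-CH3 by α-epoxidation of the C4 methylene and hydride opening at C15.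
Ring order: ring B is bought as cyclohexenone (C5 set by Rh/(R)-BINAP conjugate alkenylation). Ring A closes by aldol condensation (C10=C1). The temporary three-membered ring C1–C10–C14 closes in step 5 and is opened in step 8.
Key step: step 5

Assumption: α/β refer to the usual eudesmane drawing with C14 up; read this way, the target SMILES carries the C7 side chain α (axial, on the side of H5), and the route aims at that epimer; 1 and 23 are taken as purchasable.

Step 1
Reactants: 1 5,5-diethoxypent-1-yne
Product: 3 2-(5,5-diethoxypent-1-en-2-yl)-4,4,5,5-tetramethyl-1,3,2-dioxaborolane, via internal vinylalane 2 (not isolated)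
Conditions: iBu2AlH (1.3 equiv), Ni(dppp)Cl2 (3 mol %), THF, 0 °C to rt; then MeOBpin, 0 °C to rt
Reagents that add atoms: diisobutylaluminium hydride, CC(C)C[AlH]CC(C)C (its aluminium stays only in 2); 2-methoxy-4,4,5,5-tetramethyl-1,3,2-dioxaborolane, COB1OC(C)(C)C(C)(C)O1
Why: Nickel-catalysed Markovnikov hydroalumination of a terminal alkyl alkyne puts aluminium on the internal carbon, and aluminium-to-boron exchange gives the 1,1-disubstituted alkenylboronate; the acetal should tolerate iBu2AlH in THF at room temperature, and no stereocentre is formed.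

Step 2
Reactants: 3 2-(5,5-diethoxypent-1-en-2-yl)-4,4,5,5-tetramethyl-1,3,2-dioxaborolane; 4 cyclohex-2-en-1-one
Product: 5 (R)-3-(5,5-diethoxypent-1-en-2-yl)cyclohexan-1-one
Conditions: [Rh(acac)(C2H4)2] (3 mol %), (R)-BINAP (3.3 mol %), dioxane/H2O 10:1, 100 °C
Reagents that add atoms: none
Why: Hayashi–Miyaura asymmetric conjugate addition: the alkenylrhodium/(R)-BINAP complex inserts the enone on the face that gives the (R)-ketone (the sense known for aryl and alkenyl groups, which rank the same way here), setting C5 with H5 α, and the near-neutral medium leaves the acetal in place.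

Step 3
Reactants: 5 (R)-3-(5,5-diethoxypent-1-en-2-yl)cyclohexan-1-one
Product: 8 (4aS)-5-methylidene-3,4,4a,5,6,7-hexahydronaphthalen-1(2H)-one (eudesmane numbering: 4-methylene-1(10)-en-9-one with 5αH), via keto aldehyde 6 (not isolated), via aldol adduct 7 (not isolated)
Conditions: 0.1 M aq. HCl (cat.), THF, rt; then KOH (0.3 equiv), MeOH, high dilution, rt to 50 °C
Reagents that add atoms: water, O (its oxygen stays only in 6 and 7)
Why: Dilute acid cleaves the acetal much faster than it protonates the 1,1-disubstituted alkene, and the base-mediated intramolecular aldol condensation (6-enolexo attack of C10 on C1, then E1cB loss of water) closes ring A, because the rival aldol of C2 on C9 is reversible and could dehydrate only to a bridgehead alkene; base is used for the closure since acid strong enough to enolise the ketone would also shift the C4 methylene, and C5 is not enolisable, so its configuration holds.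

Step 4
Reactants: 8 (4aS)-5-methylidene-3,4,4a,5,6,7-hexahydronaphthalen-1(2H)-one
Product: 9 (1S,4aS)-5-methylidene-1,2,3,4,4a,5,6,7-octahydronaphthalen-1-ol (9β-hydroxy-4-methylene-octal-1(10)-ene with 5αH)
Conditions: (R)-1-methyl-3,3-diphenyltetrahydro-1H,3H-pyrrolo[1,2-c][1,3,2]oxazaborole ((R)-Me-CBS, 10 mol %), catecholborane (1.8 equiv), toluene, −78 °C; aq. NaOH work-up
Reagents that add atoms: none
Why: Corey–Bakshi–Shibata reduction: the (R)-catalyst treats the alkenyl flank C10 as the large group and passes hydride to the α face of C9, which is also the axial path favoured by the substrate, so the 9β (S) carbinol results and the minor enantiomer of 8 ends as a separable diastereomer; catecholborane at −78 °C is used because BH3 would hydroborate the C4 methylene.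

Step 5
Reactants: 9 (1S,4aS)-5-methylidene-1,2,3,4,4a,5,6,7-octahydronaphthalen-1-ol; 10 diiodomethane
Product: 12 9β-hydroxy-4-methylene-1β,10β-methanodecalin with 5αH (cyclopropyl carbinol; C14 bridges C1 and C10 on the β face), via iodomethylzinc alkoxide 11 (not isolated)
Conditions: Et2Zn (2.2 equiv), CH2I2 (2.2 equiv), CH2Cl2, −20 to 0 °C; aq. work-up
Reagents that add atoms: diethylzinc, CC[Zn]CC (its zinc stays only in 11)
Why: Et2Zn and 10 convert the 9β-hydroxyl into the iodomethylzinc alkoxide 11, and this carbenoid, activated by the second equivalent of zinc reagent as Lewis acid, hands its CH2 to C10=C1 through a concerted butterfly transition state that forms C10–C14 and C1–C14 together. The closest known reaction type is the hydroxyl-directed Simmons–Smith cyclopropanation (Furukawa reagent) of cyclic allylic alcohols, which delivers methylene syn to the oxygen. The three-membered ring C1–C10–C14 closes by a suprafacial [2+1] addition of the oxygen-bound carbenoid, so C1 and C10 are set as a cis pair and only the alkene face remains to be chosen. That face is fixed by C9: ring B of 9 is a chair with H5 and H9 axial on the α face and the C9–O bond equatorial, tilted out of the alkene plane toward the β face, so the zinc-bound CH2 reaches the β lobes with a relaxed O–Zn–C angle, whereas α delivery needs a longer reach beneath the two axial C–H bonds that flank C10. C14 therefore ends β on C10 (cis to the C9 oxygen, trans to H5), and C1 becomes the cyclopropane CH with H1 α. Site selectivity over the C4 methylene rests on the rate gain of alkoxide-bound delivery: C4=C15 lies three carbons from C9 on the far edge of ring A and can react only in the slow undirected mode, which about two equivalents of carbenoid at low temperature should leave untouched.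

Step 6
Reactants: 12 9β-hydroxy-4-methylene-1β,10β-methanodecalin
Product: 13 4α,15-epoxy-9β-hydroxy-1β,10β-methanodecalin (spiro-epoxide; oxygen α and C15 β)
Conditions: mCPBA (1.1 equiv), CH2Cl2, 0 °C
Reagents that add atoms: 3-chloroperoxybenzoic acid, O=C(OO)c1cccc(Cl)c1
Why: Prilezhaev epoxidation of the only alkene left: the peracid should approach C4 from the α (equatorial) side because the endo hydrogen of the C14 methylene, gauche to C4 like the angular methyl group of 4(15)-eudesmenes, screens the β side, which places the oxygen α and C15 β.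

Step 7
Reactants: 13 4α,15-epoxy-9β-hydroxy-1β,10β-methanodecalin
Product: 14 4β-methyl-1β,10β-methanodecalin-4α,9β-diol
Conditions: LiAlH4, THF, 0 °C to reflux; aq. work-up
Reagents that add atoms: none
Why: SN2 opening of the spiro-epoxide by hydride at the primary C15 leaves the C4–O bond untouched, so the oxygen stays 4α (equatorial) and C15 becomes the 4β-methyl group; the cyclopropane is inert to LiAlH4.

Step 8
Reactants: 14 4β-methyl-1β,10β-methanodecalin-4α,9β-diol
Product: 15 4β,10β-dimethyl-5αH-decalin-4α,9β-diol (trans-decalin)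
Conditions: H2 (3–4 atm), PtO2 (20 mol %), AcOH, rt
Reagents that add atoms: none
Why: Catalytic hydrogenolysis of an unactivated cyclopropane breaks the least substituted and most exposed bond, here C1H–C14H2, so C14 stays on C10 as the 10β-methyl group with C10 unchanged; the step is run while C9 is a carbinol because a C9 carbonyl would steer cleavage to the C10–C14 or C10–C1 bond.

Step 9
Reactants: 15 4β,10β-dimethyl-5αH-decalin-4α,9β-diol
Product: 16 4α-hydroxy-4β,10β-dimethyl-5αH-decalin-9-one
Conditions: Dess–Martin periodinane (1.2 equiv), CH2Cl2, rt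
Reagents that add atoms: none
Why: Dess–Martin oxidation converts the secondary 9-ol into the ketone and cannot touch the tertiary 4-ol; the C9 stereocentre has done its work and is reset in step 13.

Step 10
Reactants: 16 4α-hydroxy-4β,10β-dimethyl-5αH-decalin-9-one
Product: 17 4α,9-bis(trimethylsilyloxy)-4β,10β-dimethyl-5αH-octal-8-ene
Conditions: TMSOTf (2.5 equiv), Et3N (4 equiv), CH2Cl2, 0 °C
Reagents that add atoms: trimethylsilyl triflate, C[Si](C)(C)OS(=O)(=O)C(F)(F)F
Why: Soft enolisation with silyl triflate and amine: C10 is quaternary, so only the C8 enol ether can form, and the tertiary hydroxyl is silylated at the same time.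

Step 11
Reactants: 17 4α,9-bis(trimethylsilyloxy)-4β,10β-dimethyl-5αH-octal-8-ene
Product: 19 4α-hydroxy-4β,10β-dimethyl-5αH-octal-7-en-9-one, via silyl-protected enone 18 (not isolated)
Conditions: Pd(OAc)2 (1.1 equiv), MeCN, rt; then 1 M HCl (cat.), THF/H2O, 0 °C
Reagents that add atoms: none
Why: Saegusa–Ito oxidation: divalent palladium takes the enol ether to an oxo-π-allyl species that loses H7 by β-hydride elimination to give the 7-en-9-one and zerovalent palladium, and the dilute acid then frees the tertiary alcohol.

Step 12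
Reactants: 19 4α-hydroxy-4β,10β-dimethyl-5αH-octal-7-en-9-one; 20 isopropenylmagnesium bromide
Product: 21 4α-hydroxy-7α-isopropenyl-4β,10β-dimethyl-5αH-decalin-9-one (4α-hydroxy-7-epi-eudesm-11-en-9-one)
Conditions: CH2=C(CH3)MgBr (5 equiv), CuBr·SMe2 (2.5 equiv), THF, −78 to −30 °C; aq. NH4Cl
Reagents that add atoms: none
Why: Organocuprate 1,4-addition: the stereoelectronically preferred axial attack on the enone of the rigid trans-decalin comes from the α face (the side of axial H5, away from the axial 10β-methyl), the pattern known as trans-3,5 selectivity of 5-substituted cyclohexenones, and sets the 7α (axial) isopropenyl group; the surplus reagent covers the free hydroxyl.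

Step 13
Reactants: 21 4α-hydroxy-7-epi-eudesm-11-en-9-one
Product: 22 7-epi-eudesm-11-ene-4α,9β-diol
Conditions: Li, NH3(l)/THF, EtOH, −78 to −33 °C; then NH4Cl
Reagents that add atoms: none
Why: Dissolving-metal reduction of a hindered cyclohexanone gives the more stable equatorial alcohol, here 9β, since a 9α (axial) oxygen would be syn-diaxial to the 7α-isopropenyl group, whereas hydride reagents would be pushed toward the wrong epimer by that same axial group; the isolated 1,1-disubstituted alkene is not reduced.

Step 14
Reactants: 22 7-epi-eudesm-11-ene-4α,9β-diol; 23 (S)-3-methylpentanoic acid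
Product: 24 9β-[(S)-3-methylpentanoyloxy]-7-epi-eudesm-11-en-4α-ol
Conditions: 23 (1.5 equiv), DCC (1.5 equiv), DMAP (0.3 equiv), CH2Cl2, rt
Reagents that add atoms: none
Why: Steglich esterification acylates the secondary equatorial 9β-ol while the tertiary 4α-ol stays free under these conditions; the stereocentre of 23 is β to the carboxyl group and cannot epimerise.

Step 15
Reactants: 24 9β-[(S)-3-methylpentanoyloxy]-7-epi-eudesm-11-en-4α-ol
Product: 25 9β-[(S)-3-methylpentanoyloxy]-7-epi-eudesm-11(13)-ene-4α,12-diol
Conditions: SeO2 (0.5 equiv), t-BuOOH (3 equiv), CH2Cl2, 0 °C to rt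
Reagents that add atoms: tert-butyl hydroperoxide, CC(C)(C)OO; selenium dioxide, O=[Se]=O (oxygen carrier)
Why: Riley allylic oxidation (ene reaction, then [2,3]-sigmatropic shift) of an isopropenyl group, as practised on 7-isopropenyl eudesmanes, should attack the methyl group because abstraction of H7 would pass through a crowded tetrasubstituted C7=C11 alkene; any enal formed by further oxidation is carried into step 16.

Step 16
Reactants: 25 9β-[(S)-3-methylpentanoyloxy]-7-epi-eudesm-11(13)-ene-4α,12-diol
Product: 26 4α-hydroxy-9β-[(S)-3-methylpentanoyloxy]-7-epi-eudesm-11(13)-en-12-al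
Conditions: Dess–Martin periodinane (1.2 equiv), CH2Cl2, 0 °C to rt
Reagents that add atoms: none
Why: Dess–Martin oxidation of the primary allylic alcohol stops at the 2-substituted acrolein and leaves the ester and the tertiary alcohol alone.

Step 17
Reactants: 26 4α-hydroxy-9β-[(S)-3-methylpentanoyloxy]-7-epi-eudesm-11(13)-en-12-al
Product: 27 4α-hydroxy-9β-[(S)-3-methylpentanoyloxy]-7-epi-eudesm-11(13)-en-12-oic acid (CNP0471281.1)
Conditions: NaClO2, NaH2PO4, 2-methyl-2-butene, t-BuOH/H2O, rt
Reagents that add atoms: sodium chlorite, [Na+].[O-]Cl=O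
Why: Pinnick (Lindgren) oxidation turns the enal into the acrylic acid without touching the 1,1-disubstituted alkene, since 2-methyl-2-butene traps the hypochlorous acid, and gives the target.

Compound list
1 | 5,5-diethoxypent-1-yne | C#CCCC(OCC)OCC | starting material
2 | (5,5-diethoxypent-1-en-2-yl)diisobutylalane | C=C(CCC(OCC)OCC)[Al](CC(C)C)CC(C)C | intermediate
3 | 2-(5,5-diethoxypent-1-en-2-yl)-4,4,5,5-tetramethyl-1,3,2-dioxaborolane | C=C(CCC(OCC)OCC)B1OC(C)(C)C(C)(C)O1 | intermediate
4 | cyclohex-2-en-1-one | O=C1C=CCCC1 | starting material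
5 | (R)-3-(5,5-diethoxypent-1-en-2-yl)cyclohexan-1-one | C=C(CCC(OCC)OCC)[C@H]1CC(=O)CCC1 | intermediate
6 | (R)-4-(3-oxocyclohexyl)pent-4-enal | C=C(CCC=O)[C@H]1CC(=O)CCC1 | intermediate
7 | 1-hydroxy-4-methylene-5αH-decalin-9-one (aldol adduct, epimers at C1 and C10) | O=C1CCC[C@@H]2C1C(O)CCC2=C | intermediate
8 | (4aS)-5-methylidene-3,4,4a,5,6,7-hexahydronaphthalen-1(2H)-one | O=C1CCC[C@@H]2C1=CCCC2=C | intermediate
9 | (1S,4aS)-5-methylidene-1,2,3,4,4a,5,6,7-octahydronaphthalen-1-ol | C1C[C@H](O)C2=CCCC(=C)[C@@H]2C1 | intermediate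
10 | diiodomethane | ICI | starting material
11 | iodomethylzinc alkoxide of 9 | C1C[C@H](O[Zn]CI)C2=CCCC(=C)[C@@H]2C1 | intermediate
12 | 9β-hydroxy-4-methylene-1β,10β-methanodecalin (5αH) | C1C[C@H](O)[C@]23C[C@@H]3CCC(=C)[C@@H]2C1 | intermediate
13 | 4α,15-epoxy-9β-hydroxy-1β,10β-methanodecalin | C1C[C@H](O)[C@]23C[C@@H]3CC[C@]4(CO4)[C@@H]2C1 | intermediate
14 | 4β-methyl-1β,10β-methanodecalin-4α,9β-diol | C1C[C@H](O)[C@]23C[C@@H]3CC[C@@](C)(O)[C@@H]2C1 | intermediate
15 | 4β,10β-dimethyl-5αH-decalin-4α,9β-diol | C1C[C@H](O)[C@@]2(C)CCC[C@@](C)(O)[C@@H]2C1 | intermediate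
16 | 4α-hydroxy-4β,10β-dimethyl-5αH-decalin-9-one | C1CC(=O)[C@@]2(C)CCC[C@@](C)(O)[C@@H]2C1 | intermediate
17 | 4α,9-bis(trimethylsilyloxy)-4β,10β-dimethyl-5αH-octal-8-ene | C1C=C(O[Si](C)(C)C)[C@@]2(C)CCC[C@@](C)(O[Si](C)(C)C)[C@@H]2C1 | intermediate
18 | 4α-trimethylsilyloxy-4β,10β-dimethyl-5αH-octal-7-en-9-one | C1=CC(=O)[C@@]2(C)CCC[C@@](C)(O[Si](C)(C)C)[C@@H]2C1 | intermediate
19 | 4α-hydroxy-4β,10β-dimethyl-5αH-octal-7-en-9-one | C1=CC(=O)[C@@]2(C)CCC[C@@](C)(O)[C@@H]2C1 | intermediate
20 | isopropenylmagnesium bromide | C=C(C)[Mg]Br | starting material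
21 | 4α-hydroxy-7-epi-eudesm-11-en-9-one | C=C(C)[C@H]1CC(=O)[C@@]2(C)CCC[C@@](C)(O)[C@@H]2C1 | intermediate
22 | 7-epi-eudesm-11-ene-4α,9β-diol | C=C(C)[C@H]1C[C@H](O)[C@@]2(C)CCC[C@@](C)(O)[C@@H]2C1 | intermediate
23 | (S)-3-methylpentanoic acid | CC[C@H](C)CC(=O)O | starting material
24 | 9β-[(S)-3-methylpentanoyloxy]-7-epi-eudesm-11-en-4α-ol | C=C(C)[C@H]1C[C@H](OC(=O)C[C@@H](C)CC)[C@@]2(C)CCC[C@@](C)(O)[C@@H]2C1 | intermediate
25 | 9β-[(S)-3-methylpentanoyloxy]-7-epi-eudesm-11(13)-ene-4α,12-diol | C=C(CO)[C@H]1C[C@H](OC(=O)C[C@@H](C)CC)[C@@]2(C)CCC[C@@](C)(O)[C@@H]2C1 | intermediate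
26 | 4α-hydroxy-9β-[(S)-3-methylpentanoyloxy]-7-epi-eudesm-11(13)-en-12-al | C=C(C=O)[C@H]1C[C@H](OC(=O)C[C@@H](C)CC)[C@@]2(C)CCC[C@@](C)(O)[C@@H]2C1 | intermediate
27 | 4α-hydroxy-9β-[(S)-3-methylpentanoyloxy]-7-epi-eudesm-11(13)-en-12-oic acid | C=C(C(=O)O)[C@H]1C[C@H](OC(=O)C[C@@H](C)CC)[C@@]2(C)CCC[C@@](C)(O)[C@@H]2C1 | target

Total step count: 17. Longest linear sequence: 17 steps (1 to 27).

Steps most likely to fail

Step 5.
- What may go wrong: the C9–O bond of 9 lies close to the plane of the C10=C1 alkene, so facial steering by the zinc alkoxide may be weak. Surplus carbenoid may also methylenate the C4 methylene.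
- Fallback (from 9, back at 12): the carbene carbon is tied to the C9 oxygen by a covalent tether instead of a zinc–oxygen contact.
- 9 is acylated with glyoxylic acid chloride tosylhydrazone (PhNMe2, then Et3N, CH2Cl2, 0 °C) to give the diazoacetate F1.
- Slow addition of F1 to Rh2(OAc)4 (1 mol %) in CH2Cl2 gives, by intramolecular cyclopropanation, the cyclopropane-fused γ-lactone F2. Its five-membered lactone can only be cis-fused on C9–C10, so C14 must sit β, and the distant C4 methylene is out of reach.
- iBu2AlH (toluene, −78 °C) gives the lactol F3. Its open hydroxy aldehyde form loses CO with RhCl(PPh3)3 (1 equiv, toluene, reflux; Tsuji–Wilkinson decarbonylation) to give 12.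

Step 8.
- What may go wrong: cleavage of the wrong cyclopropane bond, sluggish hydrogenolysis at the hindered ring, or ionisation of the cyclopropyl carbinol in AcOH.
- Fallback (from 9, back at 15): no three-membered ring is made or cut; the angular carbon arrives by a tethered radical closure.
- 9 is treated with ethyl vinyl ether and NBS (CH2Cl2, −20 °C) to give the bromoacetal F4.
- Bu3SnH and AIBN (benzene, reflux, slow addition) close F4 by 5-exo attack on C10 (Ueno–Stork cyclisation) to the bicyclic acetal F5. Its ring is necessarily cis-fused, so C14 is β.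
- 0.1 M HCl in THF/H2O gives the lactol F6. RhCl(PPh3)3 (1 equiv, toluene, reflux) then removes the aldehyde carbon and leaves the 9β-hydroxy-10β-methyl-4-methylene decalin F7.
- mCPBA, now guided by a true axial methyl group, gives the 4α,15-epoxide F8, and LiAlH4 opens it to 15.

Step 6.
- What may go wrong: poor facial selectivity, because the cyclopropane methylene leans away from C4 and may screen the β face less well than a methyl group.
- Fallback (from 12, back at 13): the oxygen is set by osmylation, which by itself prefers the equatorial approach to methylenecyclohexanes.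
- OsO4 (2 mol %) and NMO in acetone/H2O give the 4α,9β,15-triol F9.
- TsCl in pyridine at 0 °C sulfonylates only the primary C15 hydroxyl to give the monotosylate F10.
- K2CO3 in MeOH closes F10, with the C4–O bond untouched, to 13.

Further compounds
F1 | step 5 | diazoacetate of 9 | C1C[C@H](OC(=O)C=[N+]=[N-])C2=CCCC(=C)[C@@H]2C1
F2 | step 5 | cyclopropane-fused γ-lactone (C14 carries the lactone carbonyl bound to the C9 oxygen) | C1C[C@@H]2OC(=O)[C@H]3[C@@H]4CCC(=C)[C@H](C1)[C@]234
F3 | step 5 | lactol of F2 (anomers) | C1C[C@@H]2OC(O)[C@H]3[C@@H]4CCC(=C)[C@H](C1)[C@]234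
F4 | step 8 | 2-bromo-1-ethoxyethyl ether of 9 (acetal epimers) | C1C[C@H](OC(CBr)OCC)C2=CCCC(=C)[C@@H]2C1
F5 | step 8 | cis-fused bicyclic ethyl acetal bridging the C9 oxygen and C10 through C14 | C1C[C@@H]2OC(OCC)C[C@@]23CCCC(=C)[C@@H]3C1
F6 | step 8 | lactol of F5 (anomers) | C1C[C@@H]2OC(O)C[C@@]23CCCC(=C)[C@@H]3C1
F7 | step 8 | 9β-hydroxy-10β-methyl-4-methylene-5αH-decalin | C1C[C@H](O)[C@@]2(C)CCCC(=C)[C@@H]2C1
F8 | step 8 | 4α,15-epoxy-10β-methyl-5αH-decalin-9β-ol | C1C[C@H](O)[C@@]2(C)CCC[C@]3(CO3)[C@@H]2C1
F9 | step 6 | 4β-hydroxymethyl-1β,10β-methanodecalin-4α,9β-diol | C1C[C@H](O)[C@]23C[C@@H]3CC[C@@](CO)(O)[C@@H]2C1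
F10 | step 6 | C15 mono-p-toluenesulfonate of F9 | C1C[C@H](O)[C@]23C[C@@H]3CC[C@@](COS(=O)(=O)c4ccc(C)cc4)(O)[C@@H]2C1
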